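**Retrosynthetic overview**
1. The acetate and silyl ether are adjusted last. The key cut is the bond between the ring CH2 and the alkene CH, made by a Pd-catalysed Negishi sp3–sp2 coupling of a ring alkylzinc with a (Z)-vinyl iodide that already carries the (R)-bromohydrin as its TBS ether.
2. Ring fragment: the bromocyclohexane, the only ring, is closed first by an enantioselective bromonium-initiated, allylsilane-terminated cyclization of an acyclic silylmethyl dienoate; the ester is then taken to CH2OH and CH2I.
3. The dienoate comes from methyl acetoacetate and prenyl bromide (dianion alkylation), a (Z)-enol phosphate and a Ni-catalysed coupling with Me3SiCH2MgCl.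
4. Side-chain fragment: but-3-yn-2-ol, Cu-catalysed anti-carbomagnesiation/iodination (sets Z), oxidation, α-bromination, CBS reduction (sets R), TBS ether.
5. Ring order: the single ring is formed inside the ring fragment before the fragments are joined; no ring is formed afterwards.

Assumption: the SMILES is read as (2R,3Z)-1-bromo-5-[(1R,3S)-3-bromo-2,2-dimethyl-6-methylidenecyclohexyl]-3-methylpent-3-en-2-yl acetate (ring Br and side chain cis), and the antipode of the new step-4 catalyst that gives the (1R,3S) ring is fixed in a first screening run.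

**Step 1**
Reactants: 1 methyl acetoacetate; 2 prenyl bromide (1-bromo-3-methylbut-2-ene)
Product: 4 methyl 7-methyl-3-oxooct-6-enoate, via acetoacetate dianion 3 (not isolated)
Conditions: NaH, THF, 0 °C; n-BuLi, 0 °C; then 2, 0 → 25 °C; aq. HCl
Reagents that add atoms: none
Why: Weiler dianion alkylation, in which the more basic terminal carbanion of the acetoacetate dianion displaces the allylic bromide by SN2; no stereocentre is formed.

**Step 2**
Reactants: 4 methyl 7-methyl-3-oxooct-6-enoate
Product: 6 methyl (2Z)-3-[(diethoxyphosphoryl)oxy]-7-methylocta-2,6-dienoate, via sodium enolate 5 (not isolated)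
Conditions: NaH, Et2O, 0 °C; then ClP(O)(OEt)2, 0 → 25 °C
Reagents that add atoms: diethyl chlorophosphate, CCOP(=O)(Cl)OCC
Why: O-phosphorylation of a β-keto ester enolate; in ether the sodium ion is chelated between the enolate oxygen and the ester carbonyl, so the phosphate ends up cis to CO2Me (Z).

**Step 3**
Reactants: 6 methyl (2Z)-3-[(diethoxyphosphoryl)oxy]-7-methylocta-2,6-dienoate
Product: 7 methyl (2Z)-7-methyl-3-[(trimethylsilyl)methyl]octa-2,6-dienoate
Conditions: Me3SiCH2MgCl (2 equiv), Ni(acac)2 (5 mol%), THF, 0 → 25 °C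
Reagents that add atoms: (trimethylsilyl)methylmagnesium chloride, C[Si](C)(C)C[Mg]Cl
Why: Nickel-catalysed Kumada–Corriu coupling of an enol phosphate with a Grignard reagent that has no β-hydrogen; oxidative addition to zerovalent nickel and reductive elimination retain the alkene geometry, so CH2SiMe3 is cis to CO2Me, and the bulky Grignard reagent spares the ester.

**Step 4**
Reactants: 7 methyl (2Z)-7-methyl-3-[(trimethylsilyl)methyl]octa-2,6-dienoate
Product: 8 methyl (1R,3S)-3-bromo-2,2-dimethyl-6-methylidenecyclohexane-1-carboxylate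
Conditions: NBS (1.05 equiv), chiral thiophosphoramide catalyst [(S)-3,3′-bis(2,4,6-triisopropylphenyl)-BINOL P(=S)–NH–C6H3-3,5-(CF3)2, 10 mol%], toluene/CH2Cl2 3:1, −78 °C
Reagents that add atoms: N-bromosuccinimide, O=C1CCC(=O)N1Br
Why: Proposed new method: a catalytic enantioselective bromonium-initiated cation–olefin cyclization terminated by an ester-conjugated allylsilane, in which the Lewis-basic sulfur of the chiral thiophosphoramide takes Br+ from NBS (its N–H holds the succinimide carbonyl) and passes it to one face of the electron-rich prenyl alkene only, because the enoate alkene is deactivated; C2 of the silylmethyl enoate opens the bromiranium ion anti at the tertiary carbon through a chair transition state with Br and CO2Me both equatorial (the Z geometry of 7 places CO2Me equatorial, hence the 1,3-cis ring), and the tertiary cation at C3, stabilized by the β-silicon effect, loses Me3Si to succinimidate so that only the exocyclic alkene forms; the catalyst antipode sets the C–Br centre as S and the chair then sets C1 as R; the closest known reaction types are the chiral Lewis-base/N-bromoamide enantioselective bromocyclization of arene-terminated polyenes and the Lewis-acid-promoted epoxide-initiated cyclization of allylsilane esters.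

**Step 5**
Reactants: 8 methyl (1R,3S)-3-bromo-2,2-dimethyl-6-methylidenecyclohexane-1-carboxylate
Product: 9 [(1R,3S)-3-bromo-2,2-dimethyl-6-methylidenecyclohexyl]methanol
Conditions: i-Bu2AlH (DIBAL-H, 2.5 equiv), CH2Cl2, −78 → 0 °C; aq. KNaC4H4O6 (potassium sodium tartrate)
Reagents that add atoms: none
Why: DIBAL-H ester reduction, which does not touch the hindered secondary bromide or the alkene and, being non-basic at low temperature, does not epimerize the centre next to the ester.

**Step 6**
Reactants: 9 [(1R,3S)-3-bromo-2,2-dimethyl-6-methylidenecyclohexyl]methanol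
Product: 10 (1S,3R)-1-bromo-3-(iodomethyl)-2,2-dimethyl-4-methylidenecyclohexane
Conditions: I2, PPh3, imidazole, toluene/MeCN, 0 → 50 °C
Reagents that add atoms: iodine, [I][I]
Why: Appel-type (Garegg–Samuelsson) iodination, in which iodide displaces the alkoxyphosphonium group by SN2 at the primary carbon only; the stereocentres are not involved.

**Step 7**
Reactants: 11 but-3-yn-2-ol (racemic)
Product: 13 (3Z)-4-iodo-3-methylbut-3-en-2-ol (racemic), via cyclic alkenylmagnesium alkoxide 12 (not isolated)
Conditions: MeMgBr (3 equiv), CuI (10 mol%), THF, −20 → 25 °C; then I2, −78 → 0 °C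
Reagents that add atoms: methylmagnesium bromide, C[Mg]Br; iodine, [I][I]
Why: Copper-catalysed anti-carbomagnesiation of a propargylic alkoxide (Duboudin-type): methyl adds to the internal alkyne carbon and magnesium to the terminal carbon on the opposite side, held by the alkoxide in a five-membered chelate, and iodinolysis with retention gives the (Z)-vinyl iodide; the carbinol centre is racemic and is removed in step 8.

**Step 8**
Reactants: 13 (3Z)-4-iodo-3-methylbut-3-en-2-ol (racemic)
Product: 14 (3Z)-4-iodo-3-methylbut-3-en-2-one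
Conditions: Dess–Martin periodinane, CH2Cl2, 0 → 25 °C, dark
Reagents that add atoms: none
Why: Dess–Martin oxidation of a secondary allylic alcohol under neutral conditions, which keeps the light- and nucleophile-sensitive (Z)-iodoenone geometry.

**Step 9**
Reactants: 14 (3Z)-4-iodo-3-methylbut-3-en-2-one
Product: 16 (3Z)-1-bromo-4-iodo-3-methylbut-3-en-2-one, via silyl dienol ether 15 (not isolated)
Conditions: TMSOTf, i-Pr2NEt, CH2Cl2, −78 → 0 °C; then NBS, THF, −78 °C
Reagents that add atoms: N-bromosuccinimide, O=C1CCC(=O)N1Br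
Why: α-Bromination of a ketone through its silyl enol ether: soft enolization can only occur at the acetyl methyl group, and NBS brominates the terminal carbon of the resulting 2-silyloxydiene.

**Step 10**
Reactants: 16 (3Z)-1-bromo-4-iodo-3-methylbut-3-en-2-one
Product: 17 (2R,3Z)-1-bromo-4-iodo-3-methylbut-3-en-2-ol
Conditions: (R)-2-methyl-CBS-oxazaborolidine (15 mol%), BH3·SMe2 (0.7 equiv), THF, −30 °C; MeOH
Reagents that add atoms: none
Why: Corey–Bakshi–Shibata reduction: the ketone binds the oxazaborolidine with the branched alkenyl group as the large substituent and CH2Br as the small one, so the (R)-catalyst delivers hydride to give the (2R)-bromohydrin, the same facial sense as with halomethyl aryl ketones.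

**Step 11**
Reactants: 17 (2R,3Z)-1-bromo-4-iodo-3-methylbut-3-en-2-ol
Product: 18 tert-butyl{[(2R,3Z)-1-bromo-4-iodo-3-methylbut-3-en-2-yl]oxy}dimethylsilane
Conditions: TBSOTf, 2,6-lutidine, CH2Cl2, −78 → 0 °C
Reagents that add atoms: tert-butyldimethylsilyl trifluoromethanesulfonate, CC(C)(C)[Si](C)(C)OS(=O)(=O)C(F)(F)F
Why: Silylation with a silyl triflate and a weak hindered base, which forms no alkoxide and so avoids epoxide closure of the bromohydrin; the configuration is retained.

**Step 12**
Reactants: 10 (1S,3R)-1-bromo-3-(iodomethyl)-2,2-dimethyl-4-methylidenecyclohexane; 18 tert-butyl{[(2R,3Z)-1-bromo-4-iodo-3-methylbut-3-en-2-yl]oxy}dimethylsilane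
Product: 20 tert-butyl({(2R,3Z)-1-bromo-5-[(1R,3S)-3-bromo-2,2-dimethyl-6-methylidenecyclohexyl]-3-methylpent-3-en-2-yl}oxy)dimethylsilane, via alkylzinc iodide 19 (not isolated)
Conditions: Zn dust, LiCl, THF, 35 °C; filter from Zn; then 18, Pd(dppf)Cl2 (5 mol%), THF/NMP, 25 → 40 °C
Reagents that add atoms: none
Why: Zinc insertion into the primary C–I bond (the hindered secondary bromide is inert) followed by a palladium-catalysed Negishi sp3–sp2 coupling: zerovalent palladium adds to the vinyl iodide with retention, and the wide-bite-angle dppf ligand makes reductive elimination faster than β-hydride elimination, so the Z alkene and all stereocentres are kept; excess zinc is removed first so the CH2Br group of 18 is not attacked.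

**Step 13**
Reactants: 20 tert-butyl({(2R,3Z)-1-bromo-5-[(1R,3S)-3-bromo-2,2-dimethyl-6-methylidenecyclohexyl]-3-methylpent-3-en-2-yl}oxy)dimethylsilane
Product: 21 (2R,3Z)-1-bromo-5-[(1R,3S)-3-bromo-2,2-dimethyl-6-methylidenecyclohexyl]-3-methylpent-3-en-2-ol
Conditions: HF·pyridine, pyridine, THF, 0 → 25 °C
Reagents that add atoms: none
Why: Fluoride-mediated desilylation under buffered, weakly acidic conditions, which generates no alkoxide (no epoxide from the bromohydrin) and does not isomerize the exocyclic alkene.

**Step 14**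
Reactants: 21 (2R,3Z)-1-bromo-5-[(1R,3S)-3-bromo-2,2-dimethyl-6-methylidenecyclohexyl]-3-methylpent-3-en-2-ol
Product: 22 (2R,3Z)-1-bromo-5-[(1R,3S)-3-bromo-2,2-dimethyl-6-methylidenecyclohexyl]-3-methylpent-3-en-2-yl acetate
Conditions: Ac2O, pyridine, DMAP (cat.), CH2Cl2, 0 °C
Reagents that add atoms: acetic anhydride, CC(=O)OC(C)=O
Why: DMAP-catalysed acetylation of the secondary alcohol at oxygen, with retention of configuration and without displacing either bromide.

**Compound list**
1 | methyl acetoacetate | CC(=O)CC(=O)OC | starting material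
2 | prenyl bromide (1-bromo-3-methylbut-2-ene) | CC(C)=CCBr | starting material
3 | sodium lithium dianion of methyl acetoacetate | [CH2-]C(=O)[CH-]C(=O)OC.[Na+].[Li+] | intermediate
4 | methyl 7-methyl-3-oxooct-6-enoate | CC(C)=CCCC(=O)CC(=O)OC | intermediate
5 | sodium (2Z)-1-methoxy-7-methyl-1-oxoocta-2,6-dien-3-olate | CC(C)=CCC/C([O-])=C/C(=O)OC.[Na+] | intermediate
6 | methyl (2Z)-3-[(diethoxyphosphoryl)oxy]-7-methylocta-2,6-dienoate | CC(C)=CCC/C(OP(=O)(OCC)OCC)=C/C(=O)OC | intermediate
7 | methyl (2Z)-7-methyl-3-[(trimethylsilyl)methyl]octa-2,6-dienoate | CC(C)=CCC/C(C[Si](C)(C)C)=C/C(=O)OC | intermediate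
8 | methyl (1R,3S)-3-bromo-2,2-dimethyl-6-methylidenecyclohexane-1-carboxylate | C=C1CC[C@H](Br)C(C)(C)[C@@H]1C(=O)OC | intermediate
9 | [(1R,3S)-3-bromo-2,2-dimethyl-6-methylidenecyclohexyl]methanol | C=C1CC[C@H](Br)C(C)(C)[C@@H]1CO | intermediate
10 | (1S,3R)-1-bromo-3-(iodomethyl)-2,2-dimethyl-4-methylidenecyclohexane | C=C1CC[C@H](Br)C(C)(C)[C@@H]1CI | intermediate
11 | but-3-yn-2-ol (racemic) | CC(O)C#C | starting material
12 | cyclic alkenylmagnesium alkoxide (4,5-dimethyl-2,5-dihydro-1,2-oxamagnesole, racemic) | CC1O[Mg]C=C1C | intermediate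
13 | (3Z)-4-iodo-3-methylbut-3-en-2-ol (racemic) | I/C=C(/C)C(C)O | intermediate
14 | (3Z)-4-iodo-3-methylbut-3-en-2-one | I/C=C(/C)C(C)=O | intermediate
15 | {[(3Z)-4-iodo-3-methylbuta-1,3-dien-2-yl]oxy}trimethylsilane | I/C=C(/C)C(=C)O[Si](C)(C)C | intermediate
16 | (3Z)-1-bromo-4-iodo-3-methylbut-3-en-2-one | I/C=C(/C)C(=O)CBr | intermediate
17 | (2R,3Z)-1-bromo-4-iodo-3-methylbut-3-en-2-ol | I/C=C(/C)[C@H](CBr)O | intermediate
18 | tert-butyl{[(2R,3Z)-1-bromo-4-iodo-3-methylbut-3-en-2-yl]oxy}dimethylsilane | I/C=C(/C)[C@H](CBr)O[Si](C)(C)C(C)(C)C | intermediate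
19 | {[(1R,3S)-3-bromo-2,2-dimethyl-6-methylidenecyclohexyl]methyl}zinc iodide | C=C1CC[C@H](Br)C(C)(C)[C@@H]1C[Zn]I | intermediate
20 | tert-butyl({(2R,3Z)-1-bromo-5-[(1R,3S)-3-bromo-2,2-dimethyl-6-methylidenecyclohexyl]-3-methylpent-3-en-2-yl}oxy)dimethylsilane | C=C1CC[C@H](Br)C(C)(C)[C@@H]1C/C=C(/C)[C@H](CBr)O[Si](C)(C)C(C)(C)C | intermediate
21 | (2R,3Z)-1-bromo-5-[(1R,3S)-3-bromo-2,2-dimethyl-6-methylidenecyclohexyl]-3-methylpent-3-en-2-ol | C=C1CC[C@H](Br)C(C)(C)[C@@H]1C/C=C(/C)[C@H](CBr)O | intermediate
22 | (2R,3Z)-1-bromo-5-[(1R,3S)-3-bromo-2,2-dimethyl-6-methylidenecyclohexyl]-3-methylpent-3-en-2-yl acetate | C=C1CC[C@H](Br)C(C)(C)[C@@H]1C/C=C(/C)[C@H](CBr)OC(C)=O | target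

**Step count**
Total: 14 steps. Longest linear sequence: 9 steps (steps 1–6, then 12–14); the side-chain branch is 5 steps (7–11).

**Three steps most likely to fail**

Step 4 (the proposed new cyclization). The conjugated allylsilane may capture the bromiranium ion too slowly, which would allow racemization by bromine transfer between alkenes or simple bromodesilylation, and the sense of induction is not predictable in advance. The fallback uses known chemistry, sets out from 7 and comes back at 9. Compound 7 is cyclized without enantiocontrol with Et2SBr·SbCl5Br in MeNO2 at −25 °C to racemic methyl cis-3-bromo-2,2-dimethyl-6-methylidenecyclohexane-1-carboxylate F1. DIBAL-H reduction gives racemic cis-(3-bromo-2,2-dimethyl-6-methylidenecyclohexyl)methanol F2. Acylation with (1S)-camphanic chloride (Et3N, DMAP, CH2Cl2) gives the camphanate of the (1R,3S)-alcohol F3 and the camphanate of the (1S,3R)-alcohol F4, which are separated by crystallization or chromatography. Methanolysis of F3 (K2CO3, MeOH) returns enantiopure 9.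

Step 12 (Negishi coupling). Zinc insertion at the hindered β-branched iodide may be slow, and the alkylpalladium intermediate may undergo β-hydride elimination. The fallback sets out from 10 and comes back at 20; it replaces zinc insertion by lithium–iodine exchange and a boron nucleophile. Compound 10 is treated with t-BuLi (2.1 equiv, Et2O/pentane, −78 °C) to give the alkyllithium F7, which is trapped with B-methoxy-9-BBN to give the lithium alkyl(methoxy)borate F8. F8 is coupled with 18 under Pd(dppf)Cl2, AsPh3 and aq. K3PO4 in DMF at 25 °C (B-alkyl Suzuki–Miyaura coupling) to give 20.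

Step 10 (CBS reduction). CH2Br and the branched alkenyl group may not differ enough in size for high selectivity, and the bromoketone may drift from Z to E. The fallback sets out from 16 and comes back at 17; it replaces the reagent-controlled reduction by an enzymatic kinetic resolution. Compound 16 is reduced under Luche conditions (NaBH4, CeCl3·7H2O, MeOH, −78 °C) to racemic (3Z)-1-bromo-4-iodo-3-methylbut-3-en-2-ol F5. Lipase PS (Burkholderia cepacia) with vinyl acetate in MTBE at 30 °C acylates the (S)-enantiomer to (2S,3Z)-1-bromo-4-iodo-3-methylbut-3-en-2-yl acetate F6 and leaves the (R)-alcohol 17 (at most 50%), which is isolated by chromatography.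

**Further compounds**
F1 | step 4 | racemic methyl cis-3-bromo-2,2-dimethyl-6-methylidenecyclohexane-1-carboxylate | C=C1CC[C@H](Br)C(C)(C)[C@@H]1C(=O)OC.C=C1CC[C@@H](Br)C(C)(C)[C@H]1C(=O)OC
F2 | step 4 | racemic cis-(3-bromo-2,2-dimethyl-6-methylidenecyclohexyl)methanol | C=C1CC[C@H](Br)C(C)(C)[C@@H]1CO.C=C1CC[C@@H](Br)C(C)(C)[C@H]1CO
F3 | step 4 | [(1R,3S)-3-bromo-2,2-dimethyl-6-methylidenecyclohexyl]methyl (1S,4R)-camphanate | C=C1CC[C@H](Br)C(C)(C)[C@@H]1COC(=O)[C@@]12CC[C@@](C)(C(=O)O1)C2(C)C
F4 | step 4 | [(1S,3R)-3-bromo-2,2-dimethyl-6-methylidenecyclohexyl]methyl (1S,4R)-camphanate | C=C1CC[C@@H](Br)C(C)(C)[C@H]1COC(=O)[C@@]12CC[C@@](C)(C(=O)O1)C2(C)C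
F5 | step 10 | racemic (3Z)-1-bromo-4-iodo-3-methylbut-3-en-2-ol | I/C=C(/C)C(CBr)O
F6 | step 10 | (2S,3Z)-1-bromo-4-iodo-3-methylbut-3-en-2-yl acetate | I/C=C(/C)[C@@H](CBr)OC(C)=O
F7 | step 12 | {[(1R,3S)-3-bromo-2,2-dimethyl-6-methylidenecyclohexyl]methyl}lithium | C=C1CC[C@H](Br)C(C)(C)[C@@H]1C[Li]
F8 | step 12 | lithium {[(1R,3S)-3-bromo-2,2-dimethyl-6-methylidenecyclohexyl]methyl}(methoxy)-9-borabicyclo[3.3.1]nonan-9-uide | C=C1CC[C@H](Br)C(C)(C)[C@@H]1C[B-]2(OC)C3CCCC2CCC3.[Li+]
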